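A small charge of 240 mM of free catalyst had to carry 2.7 M of starting material, so I asked first what one turnover costs it.

starting material 2.7 M; free catalyst 240 mM

    starting material ⇌ dormant form (K1 = 0.34, k1 = 0.052 s⁻¹)
    starting material + catalyst intermediate → spent catalyst (k2 = 0.12 M⁻¹ s⁻¹)
    catalyst intermediate → free catalyst + target (k3 = 4.9 s⁻¹)
    starting material + free catalyst → catalyst intermediate (k4 = 0.71 M⁻¹ s⁻¹)

- in percentages every species weighs as the starting material in it: one spent catalyst counts as two
- what has gone from starting material into another species counts as reacted, even if it can come back
- charge of starting material (flask): 2.7 M

* the form that holds most of the catalyst when 50% of the starting material are converted (free catalyst / catalyst intermediate / spent catalyst)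
* its share of the catalyst then

Spent catalyst and target both leave the catalyst intermediate, so they form in the ratio of 0.12 M⁻¹ s⁻¹ times [starting material] to 4.9 s⁻¹, however much intermediate stands. That ratio was 0.0661 at the charge and 0.0331 at 50% conversion, where [starting material] is 1.35 M. I called it the loss per turnover: spent catalyst made per target made.

Taking the intermediate as quasi-steady, [catalyst intermediate]/[free catalyst] at that point is 0.189. With nothing spent, free catalyst holds 84.1%, which is my ceiling. For a floor I charged the full 0.0661 to the largest possible target, 1.35 M. That gives 0.0893 M of spent catalyst, and free catalyst falls to 52.8%.

To tighten this, I assumed that the dormant form had not passed its equilibrium with that [starting material], 0.459 M, and subtracted it and the starting material held in the catalyst forms, which on that assumption left at least 0.674 M of target. Assuming that [starting material] fell evenly as target formed, I took a mean loss per turnover of 0.0496. That estimate narrowed my bracket for free catalyst to 60.6% to 72.4%, which made it the resting state of the round.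

The forecast said free catalyst at 68%, inside my bracket, on the grounds of “accumulating about 0.045 M spent catalyst”.

The flask gave free catalyst at 68.2%, with spent catalyst at 18.5%, at 4.32 s. At that moment the loss per turnover of 0.0331, on a target rate of 0.156 M s⁻¹, still turned 5.16 mM s⁻¹ of catalyst into spent catalyst. The step that makes spent catalyst cost the flask rate: in the run with the conversion of starting material and catalyst intermediate into spent catalyst taken away, the rate at 50% conversion was 1.26 times the actual one.

All constants were set for the occasion; the rest is arithmetic.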